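At early times, compare amounts of target, not percentages. On the list of suspects, substrate meets partner, which the gas feeds into solution, and the two give target; at the start no partner is dissolved.

the same everywhere: gas 1.7 mM (held)
- Friday's: substrate 0.013 M; run made earlier
- Saturday's: substrate 0.030 M; run made earlier
- flask: substrate 0.020 M; time 2.5 d

| Friday's: time / h | Friday's: target / % | Saturday's: time / h | Saturday's: target / % |
|---|---|---|---|
| 8.00 | 14.6 | 8.00 | 7.8 |
| 12.0 | 20.0 | 12.0 | 11.1 |
| 20.0 | 23.9 | 20.0 | 15.1 |
| 30.0 | 25.1 | 30.0 | 18.9 |
| 50.0 | 22.2 | 50.0 | 16.2 |

(scatter of a reading: 1 percentage point)

- the moment within 2.5 d at which there is most target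
- the amount of target, in percent of the substrate charged, at that time
- earliest time at which at least nineteen twentieths of that best amount are there, in d
- latest time at which they still are, in d

- in percentages every species weighs as the substrate in it: one side product counts as two
- at the start none of partner is dissolved
- on the list of suspects stand: gas <-> partner; substrate + partner -> target; 2 substrate -> side product; partner + target -> over-reaction product; target <-> isomer of the product

After 8.00 h, Friday's run holds 1.90 mM of target and Saturday's 2.34 mM. The charge rose 2.31 times but the target only 1.23 times, which is much less. So treat early target formation as nearly zero order in substrate, with the uptake of gas as partner as the candidate rate-limiting step, and leave the gap between the runs as a correction. Define the early throughput J, the mean of these two amounts of target per hour elapsed up to that reading: 0.265 mM h⁻¹. Divide Jt by the charge to get S, the share of the charge that has entered this route by time t. Later, set S against target plus what target turns into, over-reaction product and isomer. J is read at early times, so any later use is an extrapolation.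

The forecast for the flask puts the peak at 1.3 d with 22.3%, and the window from 1 d to 1.7 d, and it finds that target looks “limited by slow partner supply”. My reckoning gives no peak, only S: at that time in the flask, 41.3%. The forecast's best is about half of that share.

The flask peaks at 1.40 d with 23.1%, and its window runs from 1.02 d to 1.84 d, each within the forecast's tolerance.

    gas ⇌ partner, rate k1*(csat - [partner]) (kL = 8.20 × 10⁻⁵ s⁻¹)
    substrate + partner → target (k = 0.0150 M⁻¹ s⁻¹)
    2 substrate → side product (k = 2.50 × 10⁻⁴ M⁻¹ s⁻¹)
    partner + target → over-reaction product (k = 0.0110 M⁻¹ s⁻¹)
    target ⇌ isomer of the product (K = 0.440, k = 7.50 × 10⁻⁶ s⁻¹)

In the flask, target is made 1.29 times as fast as it is used up at 1.06 d, but 0.526 times at 2.50 d, and the peak lies between these times. At 1.40 d, target, over-reaction product and isomer hold 42.7% of the flask's charge, against S of 44.4%. In the neighbour flask with 0.080 M of substrate, they hold 19.8% at 2.50 d, against S of 19.9%, and its best is 9.08%.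

Readings and results were generated by integration with made-up constants.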